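(The data are simulated for an exercise; the scatter is artificial.)

A small charge of initiator, 2 mol% on 2.0 M of free monomer, goes into each new flask, and I must choose where to hold it for 15 min.

| flask | free monomer | initiator | temperature | remark | time |
|---|---|---|---|---|---|
| spring | 2 M | 1.3 mol% | 45 °C | run made earlier |  |
| summer | 2 M | 3 mol% | 70 °C | run made earlier |  |
| north | 2.0 M | 2 mol% | 70 °C |  | 15 min |
| south-west | 2.0 M | 2 mol% | 90 °C |  | 15 min |
| east | 2.0 M | 2 mol% | 50 °C |  | 15 min |
| north-east | 2.0 M | 2 mol% |  | at 90 °C until 10 min, from then on at 50 °C | 15 min |

| run | time / min | monomer in chains / % | free monomer / % |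
|---|---|---|---|
| spring | 3.00 | 57 | 38 |
| spring | 8.00 | 73 | 24 |
| spring | 15.0 | 72 | 25 |
| spring | 20.0 | 70 | 22 |
| spring | 30.0 | 69 | 18 |
| summer | 2.00 | 72 | 23 |
| summer | 4.00 | 71 | 20 |
| summer | 5.00 | 66 | 25 |
| summer | 8.00 | 68 | 19 |
| summer | 10.0 | 63 | 21 |

(scatter of a reading: 1.5 percentage points)

- a reading or a percentage of monomer in chains counts all its forms, free or not

1. which flask leads in amount of monomer in chains, in percent of the free monomer charged ("all alike" within 1.5 percentage points) (north / south-west / east / north-east / all alike)
2. how much monomer in chains is there at the end, in percent of the free monomer charged: north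
3. how much monomer in chains is there at the end, in percent of the free monomer charged: south-west
4. how much monomer in chains is there at the end, in percent of the free monomer charged: east
5. how much monomer in chains is there at the end, in percent of the free monomer charged: north-east

Monomer in chains and free monomer are the large quantities, so I reckon the small one: the gap in the mass balance. In the spring run their sum falls from 97.0% at 8.00 min to 87.0% at 30.0 min. That is 0.00455 min⁻¹, and I call this fraction of the charge lost per minute the leak. The summer run, read from 2.00 min to 10.0 min, gives 0.0137 min⁻¹, which is 3.01 times as fast. But that run is both hotter and richer in initiator, so I cannot separate the two, and each reading scatters by 1.5 percentage points.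

My reckoning is this: monomer in chains at the end is the charge, less free monomer, less leak times time. I take free monomer as the mean of each run's last two readings. For the flask east, 50 °C lies close to the spring temperature, so I borrow the spring leak. The reckoned gap is 6.82% and monomer in chains comes to 73.2%. For the flask north I borrow the summer leak, and monomer in chains comes to 59.4%, which is less than my figure for east. No earlier run stands at 90 °C, so I give south-west and north-east no number. Of the two flasks I can reckon, I choose the one at 50 °C.

The forecast also picks east, and its numbers are not mine: north 61%, south-west 48%, east 70%, north-east 55%. Its ground is “The balance (chains + free) then falls, so material leaks to a side product.”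

The flasks give north 54.3%, south-west 20.5%, east 75.7%, north-east 26.1%, so east leads.

    initiator → 2 initiating radical (k = 0.0204 s⁻¹, Ea = 84.0 kJ mol⁻¹)
    free monomer + initiating radical → growing radical + monomer in chains (k = 26700 M⁻¹ s⁻¹, Ea = 31.0 kJ mol⁻¹)
    free monomer + growing radical → monomer in chains + growing radical, rate k3*[growing radical]*[free monomer] (k = 1600 M⁻¹ s⁻¹, Ea = 36.0 kJ mol⁻¹)
    2 growing radical → dead chain (k = 9.00 × 10⁶ M⁻¹ s⁻¹, Ea = 20.0 kJ mol⁻¹)
    free monomer + monomer in chains → side product (k = 0.00142 M⁻¹ s⁻¹, Ea = 67.0 kJ mol⁻¹)
    crystals ⇌ monomer in chains, rate k6*(cs6 - [monomer in chains]) while solid is left; crystals form when [monomer in chains] > cs6 (solubility = 0.0760 M, k = 0.429 s⁻¹)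
    (constants at 50 °C)

In the flask east, side product at 15.0 min stands at 5.44%, less than the reckoned gap of 6.82%. Left until 1.0 h, the same flask is reckoned at a gap of 27.3%, but its side product is 14.9%. Between the two times it gains 0.00210 min⁻¹, about half the leak read from the spring run. At that later time the flask east holds free monomer at 14.1% and monomer in chains at 71.0%.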